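**Strategy**

- Retrosynthesis: the pyranone ring C is cut at C4a–C4, C4–C3 and O1–C2. This releases C4 as carbon monoxide and leaves ring A as an ortho-iodophenol and ring B as an arylacetylene that carries C2 and C3.
- Enabling feature: C4 is bonded only to C4a, C3 and its own oxygen, and O1 sits on C8a next to C4a. A one-carbon unit inserted between an ortho-iodophenol and an alkyne terminus therefore rebuilds the whole 4-pyranone. Rings A and B are both 3,4,5-trimethoxyaryl units with a local mirror plane, so no positional isomers can arise.
- Forward: iodination of 3,4,5-trimethoxyphenol and one-carbon homologation of 3,4,5-trimethoxybenzaldehyde give the two partners, with rings A and B bought intact. Ring C, the only ring made, closes last in a single carbonylative coupling–cyclisation; the phenol stays unprotected because its oxygen is the ring-closing nucleophile.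
- Stereochemistry: the target has no stereocentre and no stereogenic double bond, so nothing has to be controlled.

Key step: step 3

**Route**

Step 1
Reactants: 1 3,4,5-trimethoxyphenol
Product: 2 2-iodo-3,4,5-trimethoxyphenol
Conditions: NIS (1.0 equiv), MeCN, 0 °C, dark; aq. Na2S2O3 work-up
Reagents that add atoms: N-iodosuccinimide, O=C1CCC(=O)N1I
Why: Electrophilic aromatic iodination of a strongly activated phenol, in which the only two free ring positions are equivalent by symmetry and each lies ortho to the hydroxyl and para to a methoxy group, so mono-iodination can give only 2 and one equivalent of NIS at low temperature should hold back a second iodination.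

Step 2
Reactants: 3 3,4,5-trimethoxybenzaldehyde; 4 dimethyl (1-diazo-2-oxopropyl)phosphonate (Ohira–Bestmann reagent)
Product: 6 5-ethynyl-1,2,3-trimethoxybenzene, via diazoalkene 5 (not isolated)
Conditions: 4 (1.3 equiv), K2CO3 (2 equiv), MeOH, 0 °C to rt
Reagents that add atoms: none
Why: Seyferth–Gilbert homologation in its Ohira–Bestmann form, in which methoxide removes the acetyl group of 4 to unmask the diazomethylphosphonate anion, Horner–Wadsworth–Emmons-type olefination of the non-enolisable aldehyde gives diazoalkene 5, and loss of N2 with a 1,2-hydride shift should deliver the terminal alkyne under conditions that leave the aryl methyl ethers untouched.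

Step 3
Reactants: 2 2-iodo-3,4,5-trimethoxyphenol; 6 5-ethynyl-1,2,3-trimethoxybenzene (1.5 equiv); 7 carbon monoxide
Product: 10 5,6,7-trimethoxy-2-(3,4,5-trimethoxyphenyl)-4H-chromen-4-one, via ortho-hydroxyaryl ynone 8 (not isolated), via E-enaminone 9 (not isolated)
Conditions: PdCl2(dppf) (5 mol %; dppf = 1,1'-bis(diphenylphosphino)ferrocene), CO (20 bar), Et2NH, 120 °C, autoclave
Reagents that add atoms: none
Why: Zerovalent palladium, generated in the flask from the divalent palladium precatalyst PdCl2(dppf), should insert into the C–I bond of 2, take up CO to form an aroylpalladium species and couple this with the acetylide that diethylamine forms from 6, so that reductive elimination creates the C4a–C4 and C4–C3 bonds of ynone 8. Diethylamine then adds to the triple bond of 8 to give the E-enaminone 9, and the neighbouring phenol oxygen attacks the amine-bearing β carbon and expels diethylamine, which forms the O1–C2 bond. The closest known reaction type is the Pd-catalysed carbonylative Sonogashira coupling–cyclisation of ortho-iodophenols with terminal arylacetylenes under CO in a secondary amine, which gives flavones. Ring C, the only ring closed, forms by a net 6-endo-dig oxa-Michael closure (addition–elimination at the β carbon of 9); no stereocentre arises, so no controlling element is needed. Two selectivities are required: carbonylative over direct alkynylation (which would end in a benzofuran), secured by CO pressure, the absence of CuI and the electron-rich, doubly ortho-substituted aryl group that migrates readily to CO, and 6-endo over 5-exo closure (which would end in an aurone), secured because the enaminone places the leaving group on the β carbon. Regiochemistry within the fragments is not at issue, since the iodine of 2 already sits ortho to the hydroxyl and both aryl units are symmetric.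

**Compound list**

1 | 3,4,5-trimethoxyphenol | COc1cc(O)cc(OC)c1OC | starting material
2 | 2-iodo-3,4,5-trimethoxyphenol | COc1cc(O)c(I)c(OC)c1OC | intermediate
3 | 3,4,5-trimethoxybenzaldehyde | COc1cc(C=O)cc(OC)c1OC | starting material
4 | dimethyl (1-diazo-2-oxopropyl)phosphonate | CC(=O)C(=[N+]=[N-])P(=O)(OC)OC | starting material
5 | 5-(2-diazoethenyl)-1,2,3-trimethoxybenzene (transient diazoalkene) | COc1cc(C=C=[N+]=[N-])cc(OC)c1OC | intermediate
6 | 5-ethynyl-1,2,3-trimethoxybenzene | C#Cc1cc(OC)c(OC)c(OC)c1 | intermediate
7 | carbon monoxide | [C-]#[O+] | starting material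
8 | 1-(6-hydroxy-2,3,4-trimethoxyphenyl)-3-(3,4,5-trimethoxyphenyl)prop-2-yn-1-one (transient ynone) | COc1cc(O)c(C(=O)C#Cc2cc(OC)c(OC)c(OC)c2)c(OC)c1OC | intermediate
9 | (E)-3-(diethylamino)-1-(6-hydroxy-2,3,4-trimethoxyphenyl)-3-(3,4,5-trimethoxyphenyl)prop-2-en-1-one (transient enaminone) | CCN(CC)/C(=C/C(=O)c1c(O)cc(OC)c(OC)c1OC)c1cc(OC)c(OC)c(OC)c1 | intermediate
10 | 5,6,7-trimethoxy-2-(3,4,5-trimethoxyphenyl)-4H-chromen-4-one (5,6,7,3',4',5'-hexamethoxyflavone) | COc1cc(-c2cc(=O)c3c(OC)c(OC)c(OC)cc3o2)cc(OC)c1OC | target

**Step count**

Total steps: 3. Longest linear sequence: 2 steps (step 1 then step 3, or step 2 then step 3).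

**Steps most likely to fail, riskiest first**

1. Step 3. Oxidative addition into the hindered, electron-rich C–I bond may be sluggish. Alkynylation may also occur without CO uptake and be followed by 5-endo closure, or the aroylpalladium species may be captured by diethylamine (aminocarbonylation). The fallback sets out from 1 and 3 and comes back to the route at 10; it builds ring C by condensation instead of carbonylation. Friedel–Crafts C-acetylation of 1 ortho to the hydroxyl (AcOH, BF3·OEt2, 90 °C) should give 1-(6-hydroxy-2,3,4-trimethoxyphenyl)ethan-1-one F1. Claisen–Schmidt condensation of this ketone with 3 (KOH, EtOH, rt) should give the chalcone (E)-1-(6-hydroxy-2,3,4-trimethoxyphenyl)-3-(3,4,5-trimethoxyphenyl)prop-2-en-1-one F2. Oxidative cyclisation of the chalcone (I2 cat., DMSO, 130 °C) should then close ring C by oxa-Michael addition and dehydrogenation to give 10.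

2. Step 1. A second iodination at the remaining ortho position, or oxidation of the very electron-rich phenol to a quinone, may erode the mono-iodide. The fallback sets out from 1 and comes back at 2; it replaces electrophilic substitution by directed ortho-metalation. Protection of 1 (MOMCl, i-Pr2NEt, CH2Cl2, 0 °C to rt) should give 1,2,3-trimethoxy-5-(methoxymethoxy)benzene F3. Lithiation at the position flanked by the acetal and a methoxy group (n-BuLi, THF, 0 °C), followed by an I2 quench at −78 °C, should give 2-iodo-3,4,5-trimethoxy-1-(methoxymethoxy)benzene F4, in which only one iodine can be introduced. Acidic methanolysis (HCl, MeOH, 40 °C) should then free the phenol 2.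

3. Step 2. Addition of the diazophosphonate anion to the electron-rich, weakly electrophilic aldehyde may be slow, so that the reagent is consumed by methanol before it olefinates. The fallback sets out from 3 and comes back at 6; it uses the two-stage Corey–Fuchs sequence. Dibromo-olefination of 3 (CBr4, PPh3, CH2Cl2, 0 °C) should give 5-(2,2-dibromoethenyl)-1,2,3-trimethoxybenzene F5. Treatment with n-BuLi (2.2 equiv, THF, −78 °C), then an aqueous quench, should give 6 by lithium–bromine exchange and Fritsch–Buttenberg–Wiechell rearrangement.

**Further compounds**

F1 | step 3 | 1-(6-hydroxy-2,3,4-trimethoxyphenyl)ethan-1-one | CC(=O)c1c(O)cc(OC)c(OC)c1OC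
F2 | step 3 | (E)-1-(6-hydroxy-2,3,4-trimethoxyphenyl)-3-(3,4,5-trimethoxyphenyl)prop-2-en-1-one | COc1cc(/C=C/C(=O)c2c(O)cc(OC)c(OC)c2OC)cc(OC)c1OC
F3 | step 1 | 1,2,3-trimethoxy-5-(methoxymethoxy)benzene | COCOc1cc(OC)c(OC)c(OC)c1
F4 | step 1 | 2-iodo-3,4,5-trimethoxy-1-(methoxymethoxy)benzene | COCOc1cc(OC)c(OC)c(OC)c1I
F5 | step 2 | 5-(2,2-dibromoethenyl)-1,2,3-trimethoxybenzene | COc1cc(C=C(Br)Br)cc(OC)c1OC
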